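## Structural features

Psiguadial A (28) joins an aromadendrane sesquiterpene (numbered C1–C15: cyclopentane C1–C5, cycloheptane C1/C5–C10, gem-dimethylcyclopropane C6–C7–C11, methyl C14 on C10, methyl C15 on C4) to a 3,5-diformylphloroglucinol ring (C1″–C6″) through a benzylic carbon C7′ that also carries a phenyl group. C7′ is bonded to C4 and the C2″ oxygen to C1, so O, C2″, C1″ and C7′ bridge the cyclopentane 1,3 and form a benzoxepine inside a bicyclo[4.2.1] core whose one-carbon bridge is C5. There are seven stereocentres: C10, C1, C5, C4 and C7′ stand in an unbroken row, C6 and C7 are the cis cyclopropane carbons next to C5, and the tertiary ether carbon C1 and the all-carbon quaternary C4 are separated only by C5. With β defined as the face of the hydroazulene that carries C11, the O–C1 bond, C7′ on C4, H5 and C14 are β, while C15, H10, H6 and H7 are α. The cyclopropane opens with any cation or radical at C5, the tertiary alkyl aryl ether ionises in strong acid, and the aldehydes and free phenols are best unveiled last. The real difficulty is the quaternary C4 with its two carbon substituents the right way round, the ether at C1 and not at C5, and C7′, which must be set beside a quaternary centre. The key step exploits three facts: C6 and C7 with their cis side chains are the ozonolysis fragment of (+)-2-carene, C3 lies between C2 and C4 and can come from carbon monoxide, and the seven-membered ring closes through the C1–C5 bond.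

## Logic of the disconnections

28 to 27. The two aryl–CHO bonds at C3″ and C5″ are cut. The aldehydes are the most sensitive groups, and removing them lets every earlier intermediate be a plain aryl ether. The forward step must formylate both free ring positions, each ortho to a hydroxyl, without harming the cyclopropane or the tertiary ether.

27 to 26. The two O–CH3 bonds are cut, so the spectator phenols are carried as methyl ethers from 12. The forward cleavage must attack the methyl carbons with a nucleophile, because acid would endanger the C1–O bond and the cyclopropane.

26 to 23 and 24 (through 25). The C7′–phenyl bond is cut. With phenyl as the last substituent at C7′, the rigid bicycle decides its face, and the disconnection removes a stereocentre and a ring. The forward step needs an SN1 capture of the C7′ cation from the side of the one-carbon bridge; C4 has no hydrogen, so elimination cannot compete.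

23 to 22 to 20 to 19. No skeletal bond is cut. The C7′ alcohol goes back to the aryl ketone and the C3 methylene to the C3 ketone, which is the handle needed for the ring closure. The forward deoxygenation must avoid strong base (19 is a β-aryloxy ketone) and must leave the C7′ ketone alone.

19 to 17 (through 18) to 16. The O–C1 bond is cut, with the C5–H bond formed in the same operation, and then one ortho O–CH3 bond. A C3 ketone makes C1, and only C1, electrophilic as the β-carbon of an enone, so the ether can be closed by base without a cation near the cyclopropane. This opens the bridged ring and removes C1 and C5 as stereocentres. The forward steps need chelation-selective unmasking of one ortho oxygen, then alkene isomerisation and oxa-Michael addition.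

16 to 15. The C4–CH3 bond is cut. Methyl is put in last at C4 so that it enters anti to the cyclopropane and leaves the aroyl group β. The forward step needs C-alkylation of a 1,3-diketone.

15 to 14 to 11 and 12. The C4–C7′ bond and the C10–H bond are cut. The phloroglucinol ring enters as 12 and the dienone of 11 supplies a regiodefined dienolate. The forward step needs hydride delivery to C10 on the α face and trapping at C4.

11 to 10. The key step: C1–C5, C2–C3 and C3–C4 are cut and C3 leaves as CO. Two rings and three skeletal bonds are gained from an acyclic tether. The forward step must use the distal allene bond and insert CO faster than β-hydride loss.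

10 to 9 to 7 to 5 and 6. The allene C2–H bond goes back to a propargylic carbonate and the C1–C10 bond to ethynyl addition to a methyl ketone. The forward reduction must be SN2′.

5 to 3 and 4; 3 to 1 (through 2). The alkyne carbon C4 is removed back to the aldehyde, and the keto aldehyde is traced to the ring alkene of 1. Both ring-fusion centres of 1 are kept and become C6 and C7.

## Other disconnections considered

Alternative 1: The cut removes C4–C7′ and O–C1 together, which is the whole benzoxepine in a formal (4+3) annulation.
- Forward key step: the kinetic lithium α′-enolate of hydroazulenone A2 (C3 ketone, C1=C2, C4 bearing H and C15) would add through C4 to the ortho-quinone methide released by base from sulfone A3. The phenoxide so formed would then add to enone carbon C1 to give A1.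
- In its favour: two bonds, one ring and three stereocentres (C4, C7′, C1) arise in one operation, both aryl groups arrive in one fragment, and C7′ is set in the C–C bond-forming event. On convergence and on the number of late steps this is better than the chosen plan, which spends steps 7–11 and 15 on the same bonds.
- Equal: both plans close the ether by phenoxide addition to C1 of a C3 enone, and both are left with C3 deoxygenation, demethylation and diformylation.
- Against it here: A2 must carry C5, C10 and C15 before the annulation and is the less stable enone isomer, because with a hydrogen on C4 the alkene prefers the tetrasubstituted C4=C5 position. It is therefore not reached cleanly from 11. The α′ deprotonation competes with γ deprotonation at C5 and C10, the face selectivity at C4 rests on C6 alone, the C7′ topicity depends on an open transition state, and the quinone methide can oligomerise.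
- Comparison: the chosen plan is longer but introduces the two C7′ substituents one at a time under the control of a rigid bicycle.

Alternative 2: The cut takes the hydroazulene back to a ten-membered ring (C1–C5, C4–C7′ and O–C1 all undone) and then breaks C2–C3 so that the six-membered ring of carene reappears.
- Forward key step: KH with 18-crown-6 would convert the carene-derived 1,2-divinyl carbinol A5 into its alkoxide. Its [3,3] shift forms C2–C3 as C5–C10 breaks and gives ten-membered ketone A4 with an E C1=C10 alkene.
- In its favour: all ten carene carbons and both its stereocentres are kept, and the ring grows by four carbons in one pericyclic step with predictable alkene geometry. A biomimetic endgame then becomes possible in which a 4,5-alkene derived from A4 and a quinone methide form C4–C7′, C1–C5 and the ether in one cascade, without protecting groups or late formylation. On step economy this is better than the chosen plan.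
- Equal: the chiral-pool origin of C6 and C7.
- Against it here: A4 needs regioselective conversion of the C5 ketone into the C4=C5 alkene. The cascade passes a cyclopropylcarbinyl cation at C5, must end with ether formation at C1 and not at C10 (which needs a hydride shift), and has only ring conformation to control C4, C5, C1, C10 and C7′. Ten-membered dienes of this type are thermally and acid labile.
- Comparison: the chosen plan forms all ring bonds of the 5–7 system in one metal-templated step and then sets each stereocentre in its own step, at roughly twice the length.

Alternative 3: The cut is the C1–C5 bond of the hydroazulene, traced back by a dienone photorearrangement to the C5–C10 bond of a decalin. The 5–7 system comes from the 6–6 cross-conjugated cyclohexadienone A7, which already carries the C7′ diarylmethyl group on C4.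
- Forward key step: irradiation near 350 nm in aqueous acetic acid would bond C1 to C5. The bicyclo[3.1.0]hexenyl intermediate would open by C5–C10 cleavage with water capture at C10 to give hydroxy enone A6.
- In its favour: a classical, metal-free skeletal rearrangement, and decalin precursors are readily assembled from carene by annulation. The whole diarylmethyl unit comes in early, which is more convergent at C7′ than the chosen plan and better on that point.
- Equal: the use of carene for C6 and C7.
- Against it here: in A7 the cyclopropane is conjugated through C5 to the excited dienone, so cyclopropane opening competes. C7′ is set early with no ring to control it. A6 has C4 trigonal, so the quaternary C4, C5–H, C1–O and C10–H (after dehydration of the C10 alcohol) must all still be set after the key step.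
- Comparison: the chosen key step also creates no stereocentre, but it leaves a C3 ketone and two alkenes placed so that C10, C4, C1/C5 and C7′ are each addressed once. Here three or four centres are reset after the rearrangement, the step count would not be lower, and the photochemical step adds a scale-up burden.

Key step: step 6

Assumptions (remarks on the chemistry):
- The structures of 10 and 11 were checked atom by atom against 1 and 28. The ring-fusion carbons of (1S,6R)-1 become C6 (S) and C7 (R) of 11 with no bond to either made or broken, and no correction was needed. Allenyne 10 is kept as the bare hydrocarbon with a terminal alkyne, because C4 must stay unsubstituted so that its two carbon substituents can be added in the order acyl, then methyl.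
- Aromadendrane numbering and the α/β convention defined under "Structural features" are used for all intermediates from 11 onward.
- The carbinol carbon of 7 and the C4 and C7′ centres of 14 are formed without control; all three are erased later.
- Compounds 4, 6, 12 and 24 are taken as purchased.

## Route

Step 1
Reactants: 1 (+)-2-carene
Product: 3 (1S,3R)-2,2-dimethyl-3-(3-oxobutyl)cyclopropane-1-carbaldehyde, via ozonide 2 (not isolated)
Conditions: O3, CH2Cl2, −78 °C; then Me2S, −78 °C to rt
Reagents that add atoms: ozone, [O-][O+]=O
Why: Ozonolysis: 1,3-dipolar cycloaddition of ozone to the only alkene, rearrangement to the 1,2,4-trioxolane and reductive cleavage by Me2S give ketone and aldehyde without over-oxidation; no bond to the two ring-fusion carbons is touched, so they appear unchanged as the cis-disubstituted cyclopropane carbons (later C7 and C6).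

Step 2
Reactants: 3 (1S,3R)-2,2-dimethyl-3-(3-oxobutyl)cyclopropane-1-carbaldehyde; 4 dimethyl (1-diazo-2-oxopropyl)phosphonate
Product: 5 4-[(1R,3R)-3-ethynyl-2,2-dimethylcyclopropyl]butan-2-one
Conditions: K2CO3, MeOH, 0 °C to rt
Reagents that add atoms: none
Why: Ohira–Bestmann (Seyferth–Gilbert) homologation: methanolysis of 4 gives the diazomethylphosphonate anion, which turns the aldehyde into the terminal alkyne through a diazoalkene and a 1,2-hydride shift of the alkylidene carbene; the methyl ketone is far less electrophilic and is left alone at 0 °C, and the cyclopropyl C–H next to the aldehyde is a poor carbon acid, so the cis relationship should hold.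

Step 3
Reactants: 5 4-[(1R,3R)-3-ethynyl-2,2-dimethylcyclopropyl]butan-2-one; 6 ethynylmagnesium bromide
Product: 7 5-[(1R,3R)-3-ethynyl-2,2-dimethylcyclopropyl]-3-methylpent-1-yn-3-ol (both carbinol epimers)
Conditions: HC≡CMgBr (2.5 equiv), THF, 0 °C; aq. NH4Cl
Reagents that add atoms: none
Why: Grignard 1,2-addition to the methyl ketone; part of the reagent may be consumed by the acidic alkyne C–H, hence the excess; the new carbinol centre is formed without control and disappears in step 5.

Step 4
Reactants: 7 5-[(1R,3R)-3-ethynyl-2,2-dimethylcyclopropyl]-3-methylpent-1-yn-3-ol
Product: 9 methyl carbonate of 7, via lithium alkoxide 8 (not isolated)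
Conditions: LiN(SiMe3)2 (1.05 equiv), THF, −78 °C; then ClCO2Me, −78 to 0 °C
Reagents that add atoms: methyl chloroformate, COC(=O)Cl
Why: Alkoxycarbonylation of the tertiary lithium alkoxide (one equivalent of amide base removes the O–H before either alkyne C–H); the carbonate is the leaving group palladium needs and is chosen over a tertiary propargylic sulfonate, which would ionise or eliminate.

Step 5
Reactants: 9 methyl carbonate of 7
Product: 10 (1R,3R)-1-ethynyl-2,2-dimethyl-3-(3-methylpenta-3,4-dien-1-yl)cyclopropane
Conditions: Pd(OAc)2 (5 mol%), n-Bu3P (20 mol%), HCO2NH4 (2 equiv), THF, 40 °C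
Reagents that add atoms: none
Why: Palladium-catalysed decarboxylative formate hydrogenolysis of a propargylic carbonate: zerovalent palladium attacks in SN2′ fashion to give an allenylpalladium species, formate exchanges and loses CO2, and C–H reductive elimination at the palladium-bearing terminal carbon gives the 1,1-disubstituted allene; the allene is achiral, so both carbinol epimers converge.

Step 6
Reactants: 10 (1R,3R)-1-ethynyl-2,2-dimethyl-3-(3-methylpenta-3,4-dien-1-yl)cyclopropane
Product: 11 (6S,7R)-15-noraromadendra-1(10),4-dien-3-one
Conditions: [Rh(CO)2Cl]2 (5 mol%), CO (1 atm), toluene (0.01 M), 90 °C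
Reagents that add atoms: carbon monoxide, [C-]#[O+]
Why: Under CO the chloride-bridged dimer gives a monovalent rhodium carbonyl that binds the alkyne and the terminal (distal) π bond of the allene; oxidative cyclisation to a trivalent rhodacyclopentene forms C1–C5 and thereby closes the seven-membered ring (C1, C5–C10) through the four-atom tether C6–C9. Migratory insertion of CO into a Rh–C bond and C–C reductive elimination then form C2–C3 and C3–C4, closing the cyclopentenone and leaving the proximal allene bond as the exocyclic C1=C10 alkene. The closest known reaction type is the rhodium-catalysed allenic Pauson–Khand reaction of allenynes to bicyclo[5.3.0]deca-1,7-dien-9-ones. The carbocycle closes by intramolecular oxidative coupling (metallacycle formation), the cyclopentenone by carbonylative [2+2+1] reductive elimination. No stereocentre is created and no bond to C6 or C7 is made or broken, so both pass through unchanged. The step needs distal over proximal selectivity: the methyl group on the internal allene carbon C10 and the preference of square-planar rhodium for the less substituted π bond direct the metal to C1=C2, and reaction at the proximal bond would have to build a more strained six-membered ring with an exocyclic methylene. It also needs CO insertion to outrun β-hydride loss (Alder-ene cycloisomerisation), which the CO atmosphere and dilution secure. The cis-cyclopropane with its gem-dimethyl group holds the two chains on one side like a cis-alkene, which offsets the entropic cost of the seven-membered ring.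

Step 7
Reactants: 11 (6S,7R)-15-noraromadendra-1(10),4-dien-3-one; 12 2,4,6-trimethoxybenzaldehyde
Product: 14 4-[hydroxy(2,4,6-trimethoxyphenyl)methyl]-10αH-15-noraromadendr-1(5)-en-3-one (C4/C7′ epimer mixture), via aluminium dienolate 13 (not isolated)
Conditions: MeCu (10 mol%, from CuBr·SMe2 and MeLi), i-Bu2AlH (1.1 equiv), THF–HMPA, −50 °C; then 12, −50 to −20 °C; aq. KNaC4H4O6 (tartrate)
Reagents that add atoms: none
Why: Conjugate reduction–aldol sequence (reductive aldol): the copper-catalysed aluminium hydride is expected to add hydride to the terminus C10 of the linear dienone (1,6-addition), which is less encumbered than the cyclopropane-flanked C5 and leads to the fully conjugated dienolate 13, and this reacts through its α-carbon C4 with 12. Hydride should approach C10 from the α face, away from C11 and its inward methyl group, which sets C10 (H α, C14 β); the C4 and C7′ centres formed here are erased in steps 8 and 9.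

Step 8
Reactants: 14 4-[hydroxy(2,4,6-trimethoxyphenyl)methyl]-10αH-15-noraromadendr-1(5)-en-3-one
Product: 15 4-(2,4,6-trimethoxybenzoyl)-10αH-15-noraromadendr-1(5)-en-3-one
Conditions: Dess–Martin periodinane, NaHCO3, CH2Cl2, 0 °C to rt
Reagents that add atoms: none
Why: Dess–Martin oxidation of the β-hydroxy ketone to the 1,3-diketone under buffered conditions, so that the electron-rich benzylic alcohol does not ionise and dehydrate; C7′ becomes trigonal and C4–H doubly activated.

Step 9
Reactants: 15 4-(2,4,6-trimethoxybenzoyl)-10αH-15-noraromadendr-1(5)-en-3-one
Product: 16 4β-(2,4,6-trimethoxybenzoyl)-10αH-aromadendr-1(5)-en-3-one (C15 α)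
Conditions: MeI, K2CO3, acetone, rt
Reagents that add atoms: iodomethane, CI
Why: C-alkylation of the stabilised 1,3-diketone enolate with a soft electrophile; the enolate ring is flat and its β face is covered by C11 of the adjacent cyclopropane, so iodomethane should enter on the α face, which fixes C4 with C15 α and the aroyl group β.

Step 10
Reactants: 16 4β-(2,4,6-trimethoxybenzoyl)-10αH-aromadendr-1(5)-en-3-one
Product: 17 4β-(2-hydroxy-4,6-dimethoxybenzoyl)-10αH-aromadendr-1(5)-en-3-one
Conditions: BCl3 (2.5 equiv), CH2Cl2, −78 to −30 °C; aq. NaHCO3
Reagents that add atoms: none
Why: Chelation-controlled Lewis-acid ether cleavage: boron bridges the aryl ketone oxygen and one ortho methoxy oxygen, chloride removes that methyl group, and the resulting chelate shuts down cleavage of the second ortho and the para ether; low temperature and the absence of protic acid until the bicarbonate quench protect the tetrasubstituted alkene next to the cyclopropane.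

Step 11
Reactants: 17 4β-(2-hydroxy-4,6-dimethoxybenzoyl)-10αH-aromadendr-1(5)-en-3-one
Product: 19 3,7′-dioxo-7′-dephenyl-bis(deformyl)psiguadial A di-O-methyl ether, via conjugated enone 18 (not isolated)
Conditions: DBU (0.5 equiv), MeCN, rt
Reagents that add atoms: none
Why: Base-mediated alkene isomerisation followed by intramolecular oxa-Michael addition (7-exo-trig): removal of a C2 proton and reprotonation at C5 moves the alkene into conjugation (18), and the phenoxide, held on the β face by C4, adds to the enone β-carbon C1, so the ether can form only at C1 and only from the β face (sets C1). C5 equilibrates through the dienolate and only the epimer with H5 β, which places C6 on the open α side of the new bridge, can close (sets C5); no carbocation is formed, so the cyclopropane is safe.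

Step 12
Reactants: 19 3,7′-dioxo-7′-dephenyl-bis(deformyl)psiguadial A di-O-methyl ether
Product: 20 C3 p-toluenesulfonylhydrazone of 19
Conditions: TsNHNH2, MeOH, 50 °C
Reagents that add atoms: p-toluenesulfonyl hydrazide, Cc1ccc(cc1)S(=O)(=O)NN
Why: Condensation of the more electrophilic cyclopentanone carbonyl with the sulfonyl hydrazide; the C7′ aryl ketone is deactivated by three oxygen donors and shielded by the quaternary C4 and should not react, and neutral conditions avoid β-elimination of the aryloxy group from C1.

Step 13
Reactants: 20 C3 p-toluenesulfonylhydrazone of 19
Product: 22 7′-oxo-7′-dephenyl-bis(deformyl)psiguadial A di-O-methyl ether, via N-boryl hydrazine 21 (not isolated)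
Conditions: catecholborane (3 equiv), CHCl3, 0 °C to rt; then NaOAc·3H2O, reflux
Reagents that add atoms: none
Why: Tosylhydrazone reduction (a Wolff–Kishner-type deoxygenation without strong base): hydride adds to the C=N bond to give 21, acetate induces loss of sulfinate, and the diazene loses N2 to leave CH2 at C3; the hindered aryl ketone is inert to the borane under these conditions.

Step 14
Reactants: 22 7′-oxo-7′-dephenyl-bis(deformyl)psiguadial A di-O-methyl ether
Product: 23 7′-hydroxy-7′-dephenyl-bis(deformyl)psiguadial A di-O-methyl ether (C7′ epimers)
Conditions: LiAlH4, THF, 0 °C to rt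
Reagents that add atoms: none
Why: Hydride reduction of the hindered aryl ketone by a small, strong hydride donor; the C7′ configuration obtained does not matter because this carbon is ionised in step 15.

Step 15
Reactants: 23 7′-hydroxy-7′-dephenyl-bis(deformyl)psiguadial A di-O-methyl ether; 24 phenylmagnesium bromide
Product: 26 bis(deformyl)psiguadial A di-O-methyl ether, via benzylic chloride 25 (not isolated)
Conditions: SOCl2, pyridine, CH2Cl2, −20 to 0 °C; evaporate; then PhMgBr (3 equiv), THF, −78 to 0 °C
Reagents that add atoms: none
Why: SN1 arylation: chloride 25 ionises readily because the C7′ cation is stabilised by three oxygen donors of the arene, it cannot eliminate (C4 has no hydrogen), and it is captured by the aryl Grignard reagent. In the bicyclo[4.2.1] frame the C7′ face turned toward the two-carbon bridge C2–C3 is eclipsed by C3, so phenyl should enter from the side of the one-carbon bridge C5 (between C5 and C15), which places H7′ toward C2–C3 as in 28 and sets C7′.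

Step 16
Reactants: 26 bis(deformyl)psiguadial A di-O-methyl ether
Product: 27 bis(deformyl)psiguadial A
Conditions: NaSEt (10 equiv), DMF, 140 °C; dilute aq. HCl to pH 4
Reagents that add atoms: none
Why: Nucleophilic O-demethylation (SN2 attack of thiolate at the methyl carbons); the tertiary alkyl aryl ether cannot react by SN2 and no acid is present at high temperature, so the ether bridge and the cyclopropane should survive.

Step 17
Reactants: 27 bis(deformyl)psiguadial A
Product: 28 psiguadial A
Conditions: Cl2CHOMe (6 equiv), TiCl4 (8 equiv), CH2Cl2, −78 to 0 °C; then H2O
Reagents that add atoms: dichloromethyl methyl ether, COC(Cl)Cl; water, O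
Why: Rieche formylation (electrophilic aromatic substitution by the titanium-activated chloromethyl oxocarbenium ion, then hydrolysis); C3″ and C5″ are the only free ring positions and each is ortho to a titanium phenoxide, so both are formylated; no stereocentre is formed.

## Compound list

1 | (+)-2-carene, (1S,6R)-3,7,7-trimethylbicyclo[4.1.0]hept-2-ene | CC1=C[C@H]2[C@@H](CC1)C2(C)C | starting material
2 | ozonide of 1 (1,2,4-trioxolane across the former C2=C3 bond, mixture at the two acetal carbons) | CC12CC[C@@H]3[C@H](C(O1)OO2)C3(C)C | intermediate
3 | (1S,3R)-2,2-dimethyl-3-(3-oxobutyl)cyclopropane-1-carbaldehyde | CC(=O)CC[C@@H]1[C@H](C=O)C1(C)C | intermediate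
4 | dimethyl (1-diazo-2-oxopropyl)phosphonate | COP(=O)(OC)C(=[N+]=[N-])C(C)=O | starting material
5 | 4-[(1R,3R)-3-ethynyl-2,2-dimethylcyclopropyl]butan-2-one | CC(=O)CC[C@@H]1[C@H](C#C)C1(C)C | intermediate
6 | ethynylmagnesium bromide | C#C[Mg]Br | starting material
7 | 5-[(1R,3R)-3-ethynyl-2,2-dimethylcyclopropyl]-3-methylpent-1-yn-3-ol (both carbinol epimers) | C#CC(C)(O)CC[C@@H]1[C@H](C#C)C1(C)C | intermediate
8 | lithium alkoxide of 7 | [Li]OC(C)(C#C)CC[C@@H]1[C@H](C#C)C1(C)C | intermediate
9 | methyl carbonate of 7 | COC(=O)OC(C)(C#C)CC[C@@H]1[C@H](C#C)C1(C)C | intermediate
10 | (1R,3R)-1-ethynyl-2,2-dimethyl-3-(3-methylpenta-3,4-dien-1-yl)cyclopropane (allenyne) | C=C=C(C)CC[C@@H]1[C@H](C#C)C1(C)C | intermediate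
11 | (6S,7R)-15-noraromadendra-1(10),4-dien-3-one (tricyclic dienone, C4 unsubstituted) | CC=1CC[C@@H]2[C@H](C3=CC(=O)CC3=1)C2(C)C | intermediate
12 | 2,4,6-trimethoxybenzaldehyde | COc1cc(OC)c(C=O)c(OC)c1 | starting material
13 | diisobutylaluminium 10αH-15-noraromadendra-1(5),3-dien-3-olate | C[C@H]1CC[C@@H]2[C@H](C3=C1CC(O[Al](CC(C)C)CC(C)C)=C3)C2(C)C | intermediate
14 | 4-[hydroxy(2,4,6-trimethoxyphenyl)methyl]-10αH-15-noraromadendr-1(5)-en-3-one (C4/C7′ epimer mixture) | C[C@H]1CC[C@@H]2[C@H](C3=C1CC(=O)C3C(O)c1c(OC)cc(OC)cc1OC)C2(C)C | intermediate
15 | 4-(2,4,6-trimethoxybenzoyl)-10αH-15-noraromadendr-1(5)-en-3-one (C4 enolisable) | C[C@H]1CC[C@@H]2[C@H](C3=C1CC(=O)C3C(=O)c1c(OC)cc(OC)cc1OC)C2(C)C | intermediate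
16 | 4β-(2,4,6-trimethoxybenzoyl)-10αH-aromadendr-1(5)-en-3-one (C15 α) | C[C@H]1CC[C@@H]2[C@H](C3=C1CC(=O)[C@]3(C)C(=O)c1c(OC)cc(OC)cc1OC)C2(C)C | intermediate
17 | 4β-(2-hydroxy-4,6-dimethoxybenzoyl)-10αH-aromadendr-1(5)-en-3-one | C[C@H]1CC[C@@H]2[C@H](C3=C1CC(=O)[C@]3(C)C(=O)c1c(O)cc(OC)cc1OC)C2(C)C | intermediate
18 | 4β-(2-hydroxy-4,6-dimethoxybenzoyl)-5βH,10αH-aromadendr-1-en-3-one (conjugated enone) | C[C@H]1CC[C@@H]2[C@H]([C@H]3C1=CC(=O)[C@]3(C)C(=O)c1c(O)cc(OC)cc1OC)C2(C)C | intermediate
19 | 3,7′-dioxo-7′-dephenyl-bis(deformyl)psiguadial A di-O-methyl ether (bridged pentacyclic diketone; O–C1 β, H5 β) | C[C@H]1CC[C@@H]2[C@H]([C@@H]3[C@]4(C)C(=O)C[C@@]31Oc1cc(OC)cc(OC)c1C4=O)C2(C)C | intermediate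
20 | C3 p-toluenesulfonylhydrazone of 19 | C[C@H]1CC[C@@H]2[C@H]([C@@H]3[C@]4(C)C(=NNS(=O)(=O)c5ccc(C)cc5)C[C@@]31Oc1cc(OC)cc(OC)c1C4=O)C2(C)C | intermediate
21 | N-(1,3,2-benzodioxaborol-2-yl)-N′-tosylhydrazine at C3 of the skeleton of 19 (C3 epimers) | C[C@H]1CC[C@@H]2[C@H]([C@@H]3[C@]4(C)C(N(NS(=O)(=O)c5ccc(C)cc5)B5Oc6ccccc6O5)C[C@@]31Oc1cc(OC)cc(OC)c1C4=O)C2(C)C | intermediate
22 | 7′-oxo-7′-dephenyl-bis(deformyl)psiguadial A di-O-methyl ether | C[C@H]1CC[C@@H]2[C@H]([C@@H]3[C@]4(C)CC[C@@]31Oc1cc(OC)cc(OC)c1C4=O)C2(C)C | intermediate
23 | 7′-hydroxy-7′-dephenyl-bis(deformyl)psiguadial A di-O-methyl ether (C7′ epimers) | C[C@H]1CC[C@@H]2[C@H]([C@@H]3[C@]4(C)CC[C@@]31Oc1cc(OC)cc(OC)c1C4O)C2(C)C | intermediate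
24 | phenylmagnesium bromide | Br[Mg]c1ccccc1 | starting material
25 | 7′-chloro-7′-dephenyl-bis(deformyl)psiguadial A di-O-methyl ether (C7′ epimers) | C[C@H]1CC[C@@H]2[C@H]([C@@H]3[C@]4(C)CC[C@@]31Oc1cc(OC)cc(OC)c1C4Cl)C2(C)C | intermediate
26 | bis(deformyl)psiguadial A di-O-methyl ether | C[C@H]1CC[C@@H]2[C@H]([C@@H]3[C@]4(C)CC[C@@]31Oc1cc(OC)cc(OC)c1[C@@H]4c1ccccc1)C2(C)C | intermediate
27 | bis(deformyl)psiguadial A (diphenol) | C[C@H]1CC[C@@H]2[C@H]([C@@H]3[C@]4(C)CC[C@@]31Oc1cc(O)cc(O)c1[C@@H]4c1ccccc1)C2(C)C | intermediate
28 | psiguadial A | C[C@H]1CC[C@@H]2[C@H]([C@@H]3[C@]4(C)CC[C@@]31Oc1c(C=O)c(O)c(C=O)c(O)c1[C@@H]4c1ccccc1)C2(C)C | target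

## Step count and least certain steps

Total step count: 17. Longest linear sequence: 17 steps, from 1 to 28; compounds 4, 6, 12 and 24 are purchased.

Step 6 (key step).
- What may go wrong: the terminal alkyne may divert the catalyst into rhodium vinylidene or alkynyl species and alkyne oligomerisation. β-Hydride loss in the rhodacycle (Alder-ene cycloisomerisation) may outrun CO insertion, because closure of a seven-membered ring is slower than the usual six-membered case. Slow insertion of rhodium into the strained ring of the dienylcyclopropane product is a further drain.
- Fallback (changes the substrate design): from 10, deprotonation of the alkyne with LiN(SiMe3)2 and trapping with Me3SiCl would give the C-trimethylsilyl allenyne F1. Silyl alkynes cannot form vinylidenes and are well-behaved partners in this reaction type. The same carbonylative cyclisation would give the 4-trimethylsilyl dienone F2, and protodesilylation with Bu4NF/AcOH would return to 11.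

Step 7.
- What may go wrong: misdirected hydride delivery, to C5 (1,4-addition, which copper hydrides often prefer) or to the carbonyl instead of C10. Reduction of 12 by residual hydride and acid-induced dehydration of the electron-rich aldol are also possible.
- Fallback (C10 set by protonation instead of by hydride): from 11, a deliberately 1,4-selective conjugate hydrosilylation with [(Ph3P)CuH]6/PhMe2SiH, release of the lithium enolate with MeLi and addition to 12 would give the 5-hydro aldol with the C1=C10 alkene retained, F3. Dess–Martin oxidation would give diketone F4, MeI/K2CO3 the C4-methyl diketone F5 (C15 again anti to C11), and BCl3 the phenol F6. Under the DBU conditions of step 11 the C1=C10 alkene is drawn into conjugation by deprotonation at C2 and protonation at C10 from the open α face, C5 equilibrates as before, and ring closure would deliver 19, where the route is rejoined.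

Step 11.
- What may go wrong: the closure is reversible and may rest on the side of the open phenoxide, which is stabilised by the ortho acyl group. The phenoxide may instead add to the C3 carbonyl and cleave the non-enolisable 1,3-diketone. Long exposure to base may epimerise C10 through the cross-conjugated dienolate of 18.
- Fallback (electrophile activation instead of nucleophile activation, isomerisation decoupled from closure): from 17, brief treatment with Et3N would give enone 18, which is isolated. A Brønsted acid catalyst ((PhO)2PO2H or camphorsulfonic acid, toluene, rt) would then activate the enone carbonyl so that the neutral phenol adds to C1, with no phenoxide and no carbanion present. The route is rejoined at 19 (no new compound, F0).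

Step 15.
- What may go wrong: capture of the C7′ cation from the other face if the bridged ring is more flexible than the model assumes, and electron transfer from the Grignard reagent leading to reduction or dimerisation of the cation.
- Fallback (reversed order of the two C7′ substituents, which inverts the outcome because the group that arrives second takes the more accessible face): from 22, PhLi addition to the ketone would give the tertiary carbinol F7. Ionic hydrogenation (Et3SiH, CF3CO2H, CH2Cl2, −40 °C) would then deliver hydride to the cation and return to 26.

Step 16.
- What may go wrong: incomplete cleavage of the second methyl ether, because the first phenoxide makes the ring electron-rich and slows the second SN2 step, and thermal stress at 140 °C.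
- Fallback (formylate first, then demethylate an activated ring): from 26, Rieche diformylation (Cl2CHOMe, TiCl4) would give the dialdehyde di-O-methyl ether F8. Each methoxy group then sits ortho or para to an aldehyde and should be cleaved by n-PrSLi in DMF at 80–100 °C, which gives 28 directly.

## Further compounds

F1 | step 6 | C-trimethylsilyl derivative of allenyne 10 | C=C=C(C)CC[C@@H]1[C@H](C#C[Si](C)(C)C)C1(C)C
F2 | step 6 | 4-trimethylsilyl derivative of dienone 11 | CC=1CC[C@@H]2[C@H](C3=C([Si](C)(C)C)C(=O)CC3=1)C2(C)C
F3 | step 7 | 4-[hydroxy(2,4,6-trimethoxyphenyl)methyl]-15-noraromadendr-1(10)-en-3-one (C4, C5, C7′ epimers) | CC1=C2CC(=O)C(C(O)c3c(OC)cc(OC)cc3OC)C2[C@H]2[C@@H](CC1)C2(C)C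
F4 | step 7 | 4-(2,4,6-trimethoxybenzoyl)-15-noraromadendr-1(10)-en-3-one (C4 enolisable, C5 unassigned) | CC1=C2CC(=O)C(C(=O)c3c(OC)cc(OC)cc3OC)C2[C@H]2[C@@H](CC1)C2(C)C
F5 | step 7 | 4β-(2,4,6-trimethoxybenzoyl)aromadendr-1(10)-en-3-one (C15 α, C5 unassigned) | CC1=C2CC(=O)[C@](C)(C(=O)c3c(OC)cc(OC)cc3OC)C2[C@H]2[C@@H](CC1)C2(C)C
F6 | step 7 | 4β-(2-hydroxy-4,6-dimethoxybenzoyl)aromadendr-1(10)-en-3-one (C15 α, C5 unassigned) | CC1=C2CC(=O)[C@](C)(C(=O)c3c(O)cc(OC)cc3OC)C2[C@H]2[C@@H](CC1)C2(C)C
F0 | step 11 | none | none
F7 | step 15 | 7′-hydroxy-bis(deformyl)psiguadial A di-O-methyl ether (tertiary carbinol, C7′ unassigned) | C[C@H]1CC[C@@H]2[C@H]([C@@H]3[C@]4(C)CC[C@@]31Oc1cc(OC)cc(OC)c1C4(O)c1ccccc1)C2(C)C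
F8 | step 16 | psiguadial A di-O-methyl ether | C[C@H]1CC[C@@H]2[C@H]([C@@H]3[C@]4(C)CC[C@@]31Oc1c(C=O)c(OC)c(C=O)c(OC)c1[C@@H]4c1ccccc1)C2(C)C
A1 | alternative 1 | 3-oxo pentacyclic dimethyl ether (3-oxo derivative of 26) | C[C@H]1CC[C@@H]2[C@H]([C@@H]3[C@]4(C)C(=O)C[C@@]31Oc1cc(OC)cc(OC)c1[C@@H]4c1ccccc1)C2(C)C
A2 | alternative 1 | 5βH,10αH-aromadendr-1-en-3-one (tricyclic cyclopentenone, C4 epimerisable) | C[C@H]1CC[C@@H]2[C@H]([C@@H]3C(C)C(=O)C=C31)C2(C)C
A3 | alternative 1 | 3,5-dimethoxy-2-[phenyl(p-tolylsulfonyl)methyl]phenol (racemic) | COc1cc(O)c(C(c2ccccc2)S(=O)(=O)c2ccc(C)cc2)c(OC)c1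
A4 | alternative 2 | 5-oxo-4,5-dihydrobicyclogermacrene (ten-membered ketone, C4 unfixed) | C/C1=C\CCC(C)C(=O)[C@H]2[C@@H](CC1)C2(C)C
A5 | alternative 2 | carene-derived 1,2-divinyl carbinol: 2-isopropenyl-3-methyl-3-vinylcaran-2-ol (carbinol and vinyl-bearing centres chosen for the E alkene) | C=CC1(C)CC[C@@H]2[C@H](C1(O)C(C)=C)C2(C)C
A6 | alternative 3 | 10-hydroxy-3-oxo hydroazulenone carrying the C7′ diarylmethyl group on C4 | C[C@@]1(O)CC[C@@H]2[C@H](C3=C([C@@H](c4ccccc4)c4c(OC)cc(OC)cc4OC)C(=O)C[C@H]31)C2(C)C
A7 | alternative 3 | carene-derived decalin 1,4-dien-3-one carrying the C7′ diarylmethyl group on C4 (C10 unassigned) | CC12CC[C@@H]3[C@H](C1=C([C@@H](c1ccccc1)c1c(OC)cc(OC)cc1OC)C(=O)C=C2)C3(C)C
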